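**Plan**

- Retrosynthetic cuts, in order: (i) the eighteen benzyl ethers; (ii) the upper interflavan bond C4(top)–C8(middle); (iii) in one operation the lower interflavan bond C4(middle)–C8(bottom) and the C2–C3 bond of ring C of the middle unit. This leaves an achiral phloroglucinol (Z)-enol gallate that carries the B-ring aldehyde carbon on O1 as an O-aryl O-acetyl acetal.
- Forward: ring-A aldehyde → alkyne → (Z)-enol gallate (the middle 3-O-galloyl ester of the target is already in place) → acylal 10. Acid then triggers the cascade: C3 attacks the C2 oxocarbenium (ring C of the middle unit closes) and the resulting C4 cation is captured by C8 of benzylated epicatechin gallate. The top unit is then joined at C8 of the new ring A, and hydrogenolysis finishes.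
- Enabling feature: the 5,7-dioxygenated ring A of the middle unit (C4a, C5–O, C7–O, C8a–O1) stabilises positive charge at benzylic C4. This makes C3 of the C3=C4 styrene the nucleophile toward C2 and delivers the same C4 cation through which procyanidins are chain-extended, so its capture by C8 is of the biogenetic type.
- Stereochemistry: C2 and C3 of the top and bottom units come unchanged from (−)-epicatechin. In the middle unit, C2 is set by the chiral counter-anion, C3 by the Z geometry of the enol ester (2,3-cis), and C4 by attack anti to the 3-O-galloyl group (4β). C4 of the top unit is set the same way (4β).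

Key step: step 10

Remark: flavan numbering is used for every unit (O1, C2, C3, C4, C4a, C5–C8, C8a; rings A, B, C); β is the face anti to the 3-oxygen of an epicatechin unit.
Assumption: the sense of induction of the chiral acid in step 10 cannot be derived from precedent; the acid is used as the enantiomer found to deliver the drawn configuration.

**Route**

Step 1
Reactants: 1 2,4,6-trihydroxybenzaldehyde
Product: 2 2,4-bis(benzyloxy)-6-hydroxybenzaldehyde
Conditions: BnBr (2.1 equiv), K2CO3, DMF, 0 °C → rt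
Reagents that add atoms: benzyl bromide BrCc1ccccc1
Why: Williamson etherification, in which the phenol that is hydrogen-bonded to the formyl group is the least nucleophilic and should stay free when two equivalents of benzyl bromide are used.

Step 2
Reactants: 2 2,4-bis(benzyloxy)-6-hydroxybenzaldehyde
Product: 3 2,4-bis(benzyloxy)-6-[(triisopropylsilyl)oxy]benzaldehyde
Conditions: TIPSOTf, 2,6-lutidine, CH2Cl2, 0 °C → rt
Reagents that add atoms: triisopropylsilyl triflate CC(C)[Si](OS(=O)(=O)C(F)(F)F)(C(C)C)C(C)C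
Why: Silylation of the chelated phenol with the reactive silyl triflate gives an ether that withstands the strongly basic next step and prevents benzofuran formation from an o-alkynylphenol under ruthenium catalysis.

Step 3
Reactants: 3 2,4-bis(benzyloxy)-6-[(triisopropylsilyl)oxy]benzaldehyde
Product: 4 1,5-bis(benzyloxy)-2-ethynyl-3-[(triisopropylsilyl)oxy]benzene
Conditions: TMSCHN2, n-BuLi, THF, −78 °C → rt
Reagents that add atoms: trimethylsilyldiazomethane C[Si](C)(C)C=[N+]=[N-]
Why: Colvin rearrangement (addition of lithiated TMSCHN2, Peterson-type elimination, loss of N2 and 1,2-hydrogen shift of the alkylidene carbene) should convert the hindered, electron-rich aldehyde into the terminal alkyne in one step.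

Step 4
Reactants: 4 1,5-bis(benzyloxy)-2-ethynyl-3-[(triisopropylsilyl)oxy]benzene; 5 3,4,5-tris(benzyloxy)benzoic acid
Product: 6 (Z)-2-{2,4-bis(benzyloxy)-6-[(triisopropylsilyl)oxy]phenyl}ethenyl 3,4,5-tris(benzyloxy)benzoate
Conditions: [RuCl2(p-cymene)]2 (2 mol %), P(4-ClC6H4)3 (6 mol %), DMAP (8 mol %), toluene, 60 °C
Reagents that add atoms: none
Why: Ruthenium-vinylidene-mediated anti-Markovnikov hydro-oxycarbonylation of a terminal alkyne, a reaction type known to give (Z)-enol esters with this catalyst system; the Z geometry set here later becomes the 2,3-cis relationship.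

Step 5
Reactants: 6 (Z)-2-{2,4-bis(benzyloxy)-6-[(triisopropylsilyl)oxy]phenyl}ethenyl 3,4,5-tris(benzyloxy)benzoate
Product: 7 (Z)-2-[2,4-bis(benzyloxy)-6-hydroxyphenyl]ethenyl 3,4,5-tris(benzyloxy)benzoate
Conditions: TBAF/AcOH (1:1.2), THF, 0 °C
Reagents that add atoms: none
Why: Fluoride cleavage of the aryl silyl ether, buffered with acetic acid so that no free phenoxide is present that could take the galloyl group over from the neighbouring enol ester.

Step 6
Reactants: 8 3,4-bis(benzyloxy)benzaldehyde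
Product: 9 [3,4-bis(benzyloxy)phenyl](chloro)methyl acetate (racemic; used at once as a CH2Cl2 solution)
Conditions: AcCl, ZnCl2 (cat.), CH2Cl2, 0 °C
Reagents that add atoms: acetyl chloride CC(Cl)=O
Why: Lewis-acid-catalysed addition of an acyl chloride across an aldehyde C=O gives the α-chloroalkyl ester, a known reaction type; the product is used without isolation because the electron-rich benzylic chloride ionises easily.

Step 7
Reactants: 7 (Z)-2-[2,4-bis(benzyloxy)-6-hydroxyphenyl]ethenyl 3,4,5-tris(benzyloxy)benzoate; 9 [3,4-bis(benzyloxy)phenyl](chloro)methyl acetate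
Product: 10 [3,4-bis(benzyloxy)phenyl]{3,5-bis(benzyloxy)-2-[(Z)-2-{[3,4,5-tris(benzyloxy)benzoyl]oxy}ethenyl]phenoxy}methyl acetate (racemic at the acetal carbon; filtered through deactivated silica and used directly)
Conditions: i-Pr2NEt, CH2Cl2, −40 → 0 °C
Reagents that add atoms: none
Why: O-alkylation of the phenol by the SN1-active α-chloro ester under a hindered amine base, as in acyloxyalkyl aryl ether formation, installs the future C2 on O1 with acetate as the nucleofuge; the acetal centre is racemic but is erased on ionisation.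

Step 8
Reactants: 11 (−)-epicatechin
Product: 12 5,7,3',4'-tetra-O-benzyl-(−)-epicatechin
Conditions: BnBr (4.4 equiv), K2CO3, DMF, 0 °C → rt
Reagents that add atoms: benzyl bromide BrCc1ccccc1
Why: Williamson etherification of the four phenols only; the secondary 3-OH is not deprotonated by K2CO3 and C2 should not epimerise at room temperature.

Step 9
Reactants: 12 5,7,3',4'-tetra-O-benzyl-(−)-epicatechin; 5 3,4,5-tris(benzyloxy)benzoic acid
Product: 13 5,7,3',4'-tetra-O-benzyl-(−)-epicatechin 3-O-[3,4,5-tris(benzyloxy)benzoate]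
Conditions: DCC, DMAP, CH2Cl2, rt
Reagents that add atoms: none
Why: Steglich esterification of the axial 3-OH, with retention at C3 because only the O–H bond is involved.

Step 10
Reactants: 10 O-aryl O-acetyl acetal (see step 7); 13 5,7,3',4'-tetra-O-benzyl-(−)-epicatechin 3-O-[3,4,5-tris(benzyloxy)benzoate] (3 equiv, excess recovered)
Product: 16 perbenzylated epicatechin-3-O-gallate-(4β→8)-epicatechin-3-O-gallate, via aryloxycarbenium ion 14 (not isolated), via flavan-4-yl cation 15 (not isolated)
Conditions: 3,3'-bis(2,4,6-triisopropylphenyl)-1,1'-binaphthalene-2,2'-diyl N-(trifluoromethanesulfonyl)phosphoramidate (10 mol %, whichever enantiomer gives (2R,3R)-15), 4 Å MS, CH2Cl2/toluene 1:1, −78 → −40 °C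
Reagents that add atoms: none
Why: Proposed new method: the chiral acid protonates the acetate of acylal 10, acetic acid leaves (a far better nucleofuge than the aryloxide) and the benzylic aryloxycarbenium ion 14 forms as a contact ion pair with the chiral phosphoramidate; its carbon, the future C2, is attacked by C3 of the tethered (Z)-enol gallate because only this regiochemistry places the charge at C4, where the 5,7-dioxygenated ring A stabilises it as cation 15, and 15 is then arylated by C8 of 13 with release of the proton that returns the acid. The closest known reaction types are the Prins cyclisation of α-acetoxy ethers with Friedel–Crafts termination, Brønsted-acid-catalysed asymmetric Prins cyclisations that run through chiral-anion-paired oxocarbenium ions, and the Lewis-acid coupling of flavan-4-yl cations with C8 of benzylated flavan-3-ols. Ring C of the middle unit closes in a 6-endo-trig mode through a chair-like transition state in which the (E)-oxocarbenium carries the B-ring aryl group equatorially. C2 is set by the chiral counter-anion that shields one face of 14 (catalyst control), C3 by the alkene geometry (the acyloxy group cis to ring A is forced axial, hence 2,3-cis), and C4 by attack of 13 anti to the axial 3-O-galloyl group (3,4-trans, 4β), as for every epicatechin-type C4 cation. The step needs ring closure to outrun intermolecular arylation of 14 and protonation of the enol ester, which the tether, the low temperature and the easy ionisation of the acylal should secure, and it needs C8 over C6 selectivity in 13, which is the established preference of benzylated flavan-3-ol nucleophiles. Material from any minor enantiofacial closure ends up as a diastereomer of 16, because 13 is enantiopure, and should be removable by chromatography.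

Step 11
Reactants: 12 5,7,3',4'-tetra-O-benzyl-(−)-epicatechin
Product: 17 5,7,3',4'-tetra-O-benzyl-4β-(2-ethoxyethoxy)-(−)-epicatechin
Conditions: DDQ, 2-ethoxyethanol, CH2Cl2, rt
Reagents that add atoms: 2-ethoxyethanol CCOCCO
Why: DDQ hydride abstraction from benzylic C4 gives the ring-A-stabilised cation, which the alcohol captures anti to the 3-OH to give the 4β-ether, the standard electrophile of procyanidin synthesis.

Step 12
Reactants: 16 perbenzylated epicatechin-3-O-gallate-(4β→8)-epicatechin-3-O-gallate (1.5 equiv); 17 5,7,3',4'-tetra-O-benzyl-4β-(2-ethoxyethoxy)-(−)-epicatechin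
Product: 18 octadeca-O-benzyl ether of the target (free 3-OH on the top unit)
Conditions: TMSOTf (cat.), CH2Cl2, −78 °C, then Et3N quench
Reagents that add atoms: none
Why: Lewis-acid ionisation of the 4-alkoxy group and Friedel–Crafts capture of the C4 cation by C8 of the upper unit of 16, anti to the axial 3-OH (4β), relying on the known preference for C8 of the terminal unit of a dimeric nucleophile over the C6 positions.

Step 13
Reactants: 18 octadeca-O-benzyl ether of the target
Product: 19 CNP0279403.1, epicatechin-(4β→8)-epicatechin-3-O-gallate-(4β→8)-epicatechin-3-O-gallate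
Conditions: H2 (1 atm), Pd(OH)2/C, THF/MeOH/H2O, rt
Reagents that add atoms: none
Why: Hydrogenolysis of the eighteen benzyl ethers over Pd(OH)2/C, which should leave the two gallate esters, the interflavan bonds and all stereocentres untouched.

**Compound list**

1 | 2,4,6-trihydroxybenzaldehyde | O=Cc1c(O)cc(O)cc1O | starting material
2 | 2,4-bis(benzyloxy)-6-hydroxybenzaldehyde | O=Cc1c(O)cc(OCc9ccccc9)cc1OCc9ccccc9 | intermediate
3 | 2,4-bis(benzyloxy)-6-[(triisopropylsilyl)oxy]benzaldehyde | O=Cc1c(O[Si](C(C)C)(C(C)C)C(C)C)cc(OCc9ccccc9)cc1OCc9ccccc9 | intermediate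
4 | 1,5-bis(benzyloxy)-2-ethynyl-3-[(triisopropylsilyl)oxy]benzene | C#Cc1c(O[Si](C(C)C)(C(C)C)C(C)C)cc(OCc9ccccc9)cc1OCc9ccccc9 | intermediate
5 | 3,4,5-tris(benzyloxy)benzoic acid | OC(=O)c1cc(OCc9ccccc9)c(OCc9ccccc9)c(OCc9ccccc9)c1 | starting material
6 | (Z)-2-{2,4-bis(benzyloxy)-6-[(triisopropylsilyl)oxy]phenyl}ethenyl 3,4,5-tris(benzyloxy)benzoate | O=C(O/C=C\c1c(O[Si](C(C)C)(C(C)C)C(C)C)cc(OCc9ccccc9)cc1OCc9ccccc9)c1cc(OCc9ccccc9)c(OCc9ccccc9)c(OCc9ccccc9)c1 | intermediate
7 | (Z)-2-[2,4-bis(benzyloxy)-6-hydroxyphenyl]ethenyl 3,4,5-tris(benzyloxy)benzoate | O=C(O/C=C\c1c(O)cc(OCc9ccccc9)cc1OCc9ccccc9)c1cc(OCc9ccccc9)c(OCc9ccccc9)c(OCc9ccccc9)c1 | intermediate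
8 | 3,4-bis(benzyloxy)benzaldehyde | O=Cc1ccc(OCc9ccccc9)c(OCc9ccccc9)c1 | starting material
9 | [3,4-bis(benzyloxy)phenyl](chloro)methyl acetate, racemic | CC(=O)OC(Cl)c1ccc(OCc9ccccc9)c(OCc9ccccc9)c1 | intermediate
10 | [3,4-bis(benzyloxy)phenyl]{3,5-bis(benzyloxy)-2-[(Z)-2-{[3,4,5-tris(benzyloxy)benzoyl]oxy}ethenyl]phenoxy}methyl acetate, racemic at the acetal carbon | CC(=O)OC(Oc1cc(OCc9ccccc9)cc(OCc9ccccc9)c1/C=C\OC(=O)c1cc(OCc9ccccc9)c(OCc9ccccc9)c(OCc9ccccc9)c1)c1ccc(OCc9ccccc9)c(OCc9ccccc9)c1 | intermediate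
11 | (−)-epicatechin, (2R,3R) | O[C@@H]1Cc2c(O)cc(O)cc2O[C@@H]1c1ccc(O)c(O)c1 | starting material
12 | 5,7,3',4'-tetra-O-benzyl-(−)-epicatechin | O[C@@H]1Cc2c(OCc9ccccc9)cc(OCc9ccccc9)cc2O[C@@H]1c1ccc(OCc9ccccc9)c(OCc9ccccc9)c1 | intermediate
13 | 5,7,3',4'-tetra-O-benzyl-(−)-epicatechin 3-O-[3,4,5-tris(benzyloxy)benzoate] | O=C(O[C@@H]1Cc2c(OCc9ccccc9)cc(OCc9ccccc9)cc2O[C@@H]1c1ccc(OCc9ccccc9)c(OCc9ccccc9)c1)c1cc(OCc9ccccc9)c(OCc9ccccc9)c(OCc9ccccc9)c1 | intermediate
14 | aryloxycarbenium ion from 10 after loss of acetate (future C2 cationic, Z-enol gallate intact) | O=C(O/C=C\c1c(OCc9ccccc9)cc(OCc9ccccc9)cc1[O+]=Cc1ccc(OCc9ccccc9)c(OCc9ccccc9)c1)c1cc(OCc9ccccc9)c(OCc9ccccc9)c(OCc9ccccc9)c1 | intermediate (not isolated)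
15 | (2R,3R)-5,7,3',4'-tetrakis(benzyloxy)-3-{[3,4,5-tris(benzyloxy)benzoyl]oxy}flavan-4-yl cation, 2,3-cis | O=C(O[C@@H]1[CH+]c2c(OCc9ccccc9)cc(OCc9ccccc9)cc2O[C@@H]1c1ccc(OCc9ccccc9)c(OCc9ccccc9)c1)c1cc(OCc9ccccc9)c(OCc9ccccc9)c(OCc9ccccc9)c1 | intermediate (not isolated)
16 | perbenzylated epicatechin-3-O-gallate-(4β→8)-epicatechin-3-O-gallate (fourteen benzyl ethers; upper unit 2,3-cis-3,4-trans) | O=C(O[C@@H]1[C@@H](c2c(OCc9ccccc9)cc(OCc9ccccc9)c3c2O[C@H](c2ccc(OCc9ccccc9)c(OCc9ccccc9)c2)[C@H](OC(=O)c2cc(OCc9ccccc9)c(OCc9ccccc9)c(OCc9ccccc9)c2)C3)c2c(OCc9ccccc9)cc(OCc9ccccc9)cc2O[C@@H]1c1ccc(OCc9ccccc9)c(OCc9ccccc9)c1)c1cc(OCc9ccccc9)c(OCc9ccccc9)c(OCc9ccccc9)c1 | intermediate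
17 | 5,7,3',4'-tetra-O-benzyl-4β-(2-ethoxyethoxy)-(−)-epicatechin (2,3-cis-3,4-trans) | CCOCCO[C@H]1c2c(OCc9ccccc9)cc(OCc9ccccc9)cc2O[C@H](c2ccc(OCc9ccccc9)c(OCc9ccccc9)c2)[C@@H]1O | intermediate
18 | octadeca-O-benzyl ether of the target: epicatechin-(4β→8)-epicatechin-3-O-gallate-(4β→8)-epicatechin-3-O-gallate with all phenols benzylated | O=C(O[C@@H]1[C@@H](c2c(OCc9ccccc9)cc(OCc9ccccc9)c3c2O[C@H](c2ccc(OCc9ccccc9)c(OCc9ccccc9)c2)[C@H](OC(=O)c2cc(OCc9ccccc9)c(OCc9ccccc9)c(OCc9ccccc9)c2)C3)c2c(OCc9ccccc9)cc(OCc9ccccc9)c([C@H]3c4c(OCc9ccccc9)cc(OCc9ccccc9)cc4O[C@H](c4ccc(OCc9ccccc9)c(OCc9ccccc9)c4)[C@@H]3O)c2O[C@@H]1c1ccc(OCc9ccccc9)c(OCc9ccccc9)c1)c1cc(OCc9ccccc9)c(OCc9ccccc9)c(OCc9ccccc9)c1 | intermediate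
19 | CNP0279403.1, epicatechin-(4β→8)-epicatechin-3-O-gallate-(4β→8)-epicatechin-3-O-gallate | O=C(O[C@@H]1[C@@H](c2c(O)cc(O)c3c2O[C@H](c2ccc(O)c(O)c2)[C@H](OC(=O)c2cc(O)c(O)c(O)c2)C3)c2c(O)cc(O)c([C@H]3c4c(O)cc(O)cc4O[C@H](c4ccc(O)c(O)c4)[C@@H]3O)c2O[C@@H]1c1ccc(O)c(O)c1)c1cc(O)c(O)c(O)c1 | target

**Step count and risks**

Total step count: 13. Longest linear sequence: 9 steps (steps 1, 2, 3, 4, 5, 7, 10, 12, 13).

Steps most likely to fail:

1. Step 10 (Proposed new method). The chiral anion may discriminate the two faces of the large, handle-free ion 14 poorly. The acid may protonate the enol ester alkene instead of ionising the acylal. Ion 14 may be arylated intermolecularly by 13 before the ring closes. The fallback uses known chemistry only, sets out from 17 and comes back at 16. Steglich esterification of the 3-OH of 17 with acid 5 (DCC, DMAP, CH2Cl2) should give 5,7,3',4'-tetra-O-benzyl-4β-(2-ethoxyethoxy)-(−)-epicatechin 3-O-[3,4,5-tris(benzyloxy)benzoate] F1. TMSOTf-catalysed condensation of F1 with an excess of 13 (CH2Cl2, −78 °C) should then give 16. This is the established semisynthetic entry; it gives up the de novo closure of ring C and takes all stereocentres from the chiral pool.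

2. Step 7. The chloro ester 9 may revert to aldehyde 8 and acetyl chloride, which would acetylate phenol 7. The galloyl group may migrate from the enol oxygen to the phenol oxygen under base. Acylal 10 may ionise during handling. The fallback sets out from 8 (with phenol 7) and comes back at ion 14. Aldehyde 8 and 1H-benzotriazole should give the hemiaminal [3,4-bis(benzyloxy)phenyl](1H-benzotriazol-1-yl)methanol F2. Thionyl chloride should convert it into 1-{[3,4-bis(benzyloxy)phenyl](chloro)methyl}-1H-benzotriazole F3, a storable reagent. Alkylation of 7 with F3 (i-Pr2NEt, CH2Cl2) should give the benzotriazolyl acetal (Z)-2-[2-{[3,4-bis(benzyloxy)phenyl](1H-benzotriazol-1-yl)methoxy}-4,6-bis(benzyloxy)phenyl]ethenyl 3,4,5-tris(benzyloxy)benzoate F4. F4 is a bench-stable equivalent of 10 that loses benzotriazole on N-protonation (or with ZnBr2) to give the same ion 14.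

3. Step 12. Electrophile 17 may self-condense through its own free C8, product 18 may be chain-extended further, and attack may occur at the C6 positions of 16. The fallback blocks C8 of the electrophile with bromine; it sets out from 12 and comes back at 19. NBS (CH2Cl2, −78 °C → rt) should give 8-bromo-5,7,3',4'-tetra-O-benzyl-(−)-epicatechin F5. DDQ and 2-ethoxyethanol should give 8-bromo-5,7,3',4'-tetra-O-benzyl-4β-(2-ethoxyethoxy)-(−)-epicatechin F6, which cannot act as a nucleophile and can be used in excess. TMSOTf-catalysed coupling with 16 should give the 8-bromo derivative of 18 (bromine at C8 of the top unit) F7. Hydrogenolysis (H2, Pd(OH)2/C, Et3N, THF/MeOH/H2O) should remove the bromine together with the benzyl groups to give 19.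

**Further compounds**

F1 | step 10 | 5,7,3',4'-tetra-O-benzyl-4β-(2-ethoxyethoxy)-(−)-epicatechin 3-O-[3,4,5-tris(benzyloxy)benzoate] | CCOCCO[C@H]1c2c(OCc9ccccc9)cc(OCc9ccccc9)cc2O[C@H](c2ccc(OCc9ccccc9)c(OCc9ccccc9)c2)[C@@H]1OC(=O)c1cc(OCc9ccccc9)c(OCc9ccccc9)c(OCc9ccccc9)c1
F2 | step 7 | [3,4-bis(benzyloxy)phenyl](1H-benzotriazol-1-yl)methanol, racemic | OC(c1ccc(OCc9ccccc9)c(OCc9ccccc9)c1)n1nnc2ccccc21
F3 | step 7 | 1-{[3,4-bis(benzyloxy)phenyl](chloro)methyl}-1H-benzotriazole, racemic | ClC(c1ccc(OCc9ccccc9)c(OCc9ccccc9)c1)n1nnc2ccccc21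
F4 | step 7 | (Z)-2-[2-{[3,4-bis(benzyloxy)phenyl](1H-benzotriazol-1-yl)methoxy}-4,6-bis(benzyloxy)phenyl]ethenyl 3,4,5-tris(benzyloxy)benzoate, racemic | O=C(O/C=C\c1c(OC(c2ccc(OCc9ccccc9)c(OCc9ccccc9)c2)n2nnc3ccccc32)cc(OCc9ccccc9)cc1OCc9ccccc9)c1cc(OCc9ccccc9)c(OCc9ccccc9)c(OCc9ccccc9)c1
F5 | step 12 | 8-bromo-5,7,3',4'-tetra-O-benzyl-(−)-epicatechin | O[C@@H]1Cc2c(OCc9ccccc9)cc(OCc9ccccc9)c(Br)c2O[C@@H]1c1ccc(OCc9ccccc9)c(OCc9ccccc9)c1
F6 | step 12 | 8-bromo-5,7,3',4'-tetra-O-benzyl-4β-(2-ethoxyethoxy)-(−)-epicatechin | CCOCCO[C@H]1c2c(OCc9ccccc9)cc(OCc9ccccc9)c(Br)c2O[C@H](c2ccc(OCc9ccccc9)c(OCc9ccccc9)c2)[C@@H]1O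
F7 | step 12 | 8-bromo derivative of 18 (bromine at C8 of the top unit) | O=C(O[C@@H]1[C@@H](c2c(OCc9ccccc9)cc(OCc9ccccc9)c3c2O[C@H](c2ccc(OCc9ccccc9)c(OCc9ccccc9)c2)[C@H](OC(=O)c2cc(OCc9ccccc9)c(OCc9ccccc9)c(OCc9ccccc9)c2)C3)c2c(OCc9ccccc9)cc(OCc9ccccc9)c([C@H]3c4c(OCc9ccccc9)cc(OCc9ccccc9)c(Br)c4O[C@H](c4ccc(OCc9ccccc9)c(OCc9ccccc9)c4)[C@@H]3O)c2O[C@@H]1c1ccc(OCc9ccccc9)c(OCc9ccccc9)c1)c1cc(OCc9ccccc9)c(OCc9ccccc9)c(OCc9ccccc9)c1
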